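**Plan**

- Retrosynthesis: the C3 methyl is traced back to a C3 CH2OMe group (C–O reduction). The furan is then opened at O1–C2 and C3–CH2, which returns the CH2OMe to O1 as the methoxymethyl ether of a 2-alkynylphenol. Next cuts: ring A–alkyne bond (Sonogashira), C7–allyl (Claisen), C7a–O (Baeyer–Villiger of an aldehyde).
- Enabling feature: in the benzofuran (O1, C2 aryl, C3 methyl, C3a, C4 H, C5 OMe, C6 OH, C7 allyl, C7a) the C3 methyl carbon lies 1,3 to O1 across C2. It can therefore travel on the C7a oxygen as the CH2 of an acetal and be handed to C3 while the furan ring closes.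
- Forward order: ring A is dressed first (C6–OH masked, C7a oxygen installed, allyl placed on C7, acetal put on the C7a oxygen). The trimethoxyphenyl alkyne is then joined, the furan ring (the only ring formed) closes with the acetal shift, and one acidic silane reduction finishes.
- Stereochemistry: the target has no stereocentre and no stereogenic double bond, so nothing has to be set.

Key step: step 7

Assumption: in step 8 the benzofuran-3-ylmethyl ether is taken to ionise faster than the aryl acetal is cleaved, so 12 is the in-flask intermediate.

**Route**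

Step 1
Reactants: 1 2-bromo-5-hydroxy-4-methoxybenzaldehyde
Product: 2 2-bromo-4-methoxy-5-(methoxymethoxy)benzaldehyde
Conditions: MOMCl, i-Pr2NEt, CH2Cl2, 0 °C → rt
Reagents that add atoms: chloromethyl methyl ether, COCCl
Why: Williamson-type O-alkylation of the phenol with the chloromethyl ether under amine base leaves the aldehyde untouched and masks the future C6–OH as an acetal that should survive peracid, heat, base and the metal catalysts.

Step 2
Reactants: 2 2-bromo-4-methoxy-5-(methoxymethoxy)benzaldehyde
Product: 4 2-bromo-4-methoxy-5-(methoxymethoxy)phenol, via aryl formate 3 (not isolated)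
Conditions: mCPBA (1.2 equiv), CH2Cl2, 0 °C → rt; then K2CO3 (cat.), MeOH, rt
Reagents that add atoms: 3-chloroperoxybenzoic acid, O=C(OO)c1cccc(Cl)c1
Why: Baeyer–Villiger (Dakin-type) oxidation, in which the aryl group, made migration-prone by the para methoxy group, shifts to oxygen to give the formate that methanol then cleaves; no alkene is in the molecule yet, so the peracid has a single site of attack.

Step 3
Reactants: 4 2-bromo-4-methoxy-5-(methoxymethoxy)phenol; 5 allyl bromide
Product: 6 1-(allyloxy)-2-bromo-4-methoxy-5-(methoxymethoxy)benzene
Conditions: K2CO3, DMF, rt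
Reagents that add atoms: none
Why: Williamson ether synthesis of the phenoxide with a reactive allylic bromide should be clean, and the acetal is stable to carbonate.

Step 4
Reactants: 6 1-(allyloxy)-2-bromo-4-methoxy-5-(methoxymethoxy)benzene
Product: 7 2-allyl-6-bromo-4-methoxy-3-(methoxymethoxy)phenol
Conditions: PhNEt2, 190 °C
Reagents that add atoms: none
Why: Aromatic Claisen rearrangement ([3,3]-sigmatropic shift) in which the bromine blocks one ortho carbon, since a shift onto it gives a dienone that cannot tautomerise and reverts, so the allyl group should settle on the free ortho carbon between the two oxygens and the ring rearomatises to the phenol.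

Step 5
Reactants: 7 2-allyl-6-bromo-4-methoxy-3-(methoxymethoxy)phenol
Product: 8 3-allyl-1-bromo-5-methoxy-2,4-bis(methoxymethoxy)benzene
Conditions: NaH, THF, 0 °C; then MOMCl, 0 °C → rt
Reagents that add atoms: chloromethyl methyl ether, COCCl
Why: Williamson-type O-alkylation of the preformed sodium phenoxide overcomes the flanking allyl and bromo groups and installs the acetal whose CH2OMe unit later becomes the C3 carbon.

Step 6
Reactants: 8 3-allyl-1-bromo-5-methoxy-2,4-bis(methoxymethoxy)benzene; 9 5-ethynyl-1,2,3-trimethoxybenzene
Product: 10 5-{[3-allyl-5-methoxy-2,4-bis(methoxymethoxy)phenyl]ethynyl}-1,2,3-trimethoxybenzene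
Conditions: Pd(PhCN)2Cl2 (3 mol%), P(t-Bu)3·HBF4 (6 mol%), CuI (2 mol%), i-Pr2NH, 1,4-dioxane, rt → 50 °C, degassed
Reagents that add atoms: none
Why: Sonogashira coupling, in which the bulky electron-rich phosphine lets zerovalent palladium insert into the electron-rich, ortho-substituted aryl bromide under mild conditions; with both phenols capped, the alkyne cannot cyclise prematurely, and the isolated allyl group is a much slower partner than the copper acetylide.

Step 7
Reactants: 10 5-{[3-allyl-5-methoxy-2,4-bis(methoxymethoxy)phenyl]ethynyl}-1,2,3-trimethoxybenzene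
Product: 11 7-allyl-5-methoxy-6-(methoxymethoxy)-3-(methoxymethyl)-2-(3,4,5-trimethoxyphenyl)benzofuran
Conditions: PtCl2 (5 mol%), 1,5-cyclooctadiene (20 mol%), toluene, 40 °C
Reagents that add atoms: none
Why: Divalent platinum (PtCl2, kept soluble and active by the diene) binds the alkyne, the acetal oxygen on C7a adds anti to the metal at the alkyne carbon that carries the trimethoxyphenyl ring, and the oxonium ion so formed gives up its methoxymethyl group to the C3 vinyl–platinum carbon, which frees the catalyst. The closest known reaction type is the PtCl2–olefin-catalysed carboalkoxylation of o-alkynylphenyl acetals to 3-(alkoxyalkyl)benzofurans. The furan ring closes in a 5-endo-dig mode to form O1–C2, and the 1,3 oxygen-to-carbon shift forms C3–CH2. No stereocentre is created. The step needs transfer of the CH2OMe group to C3 in preference to its loss (which would leave C3–H): toluene keeps the oxonium/vinyl–platinum pair tight so the transfer stays intramolecular, and the vinyl–platinum carbon is the strongest nucleophile present. The step also needs the other acetal and the alkene to stay out: the C6 acetal oxygen is para to the alkyne and the allyl group is meta to it, so neither can reach the activated triple bond.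

Step 8
Reactants: 11 7-allyl-5-methoxy-6-(methoxymethoxy)-3-(methoxymethyl)-2-(3,4,5-trimethoxyphenyl)benzofuran
Product: 13 7-allyl-5-methoxy-3-methyl-2-(3,4,5-trimethoxyphenyl)benzofuran-6-ol, via C3-methyl MOM ether 12 (not isolated)
Conditions: Et3SiH (6 equiv), CF3CO2H, CH2Cl2, 0 °C → rt
Reagents that add atoms: none
Why: Ionic hydrogenation, in which acid ionises the C3 CH2OMe group to a benzofuran-3-ylmethyl cation stabilised by O1 and the C2 aryl ring and the silane reduces it to methyl, while the same acid cleaves the aryl acetal with the silane scavenging the methoxymethyl cation; the monosubstituted allyl alkene gives no stabilised cation and should not be reduced at this temperature.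

**Compound list**

1 | 2-bromo-5-hydroxy-4-methoxybenzaldehyde | COc1cc(Br)c(C=O)cc1O | starting material
2 | 2-bromo-4-methoxy-5-(methoxymethoxy)benzaldehyde | COCOc1cc(C=O)c(Br)cc1OC | intermediate
3 | 2-bromo-4-methoxy-5-(methoxymethoxy)phenyl formate | COCOc1cc(OC=O)c(Br)cc1OC | intermediate
4 | 2-bromo-4-methoxy-5-(methoxymethoxy)phenol | COCOc1cc(O)c(Br)cc1OC | intermediate
5 | allyl bromide | C=CCBr | starting material
6 | 1-(allyloxy)-2-bromo-4-methoxy-5-(methoxymethoxy)benzene | C=CCOc1cc(OCOC)c(OC)cc1Br | intermediate
7 | 2-allyl-6-bromo-4-methoxy-3-(methoxymethoxy)phenol | C=CCc1c(O)c(Br)cc(OC)c1OCOC | intermediate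
8 | 3-allyl-1-bromo-5-methoxy-2,4-bis(methoxymethoxy)benzene | C=CCc1c(OCOC)c(Br)cc(OC)c1OCOC | intermediate
9 | 5-ethynyl-1,2,3-trimethoxybenzene | C#Cc1cc(OC)c(OC)c(OC)c1 | starting material
10 | 5-{[3-allyl-5-methoxy-2,4-bis(methoxymethoxy)phenyl]ethynyl}-1,2,3-trimethoxybenzene | C=CCc1c(OCOC)c(OC)cc(C#Cc2cc(OC)c(OC)c(OC)c2)c1OCOC | intermediate
11 | 7-allyl-5-methoxy-6-(methoxymethoxy)-3-(methoxymethyl)-2-(3,4,5-trimethoxyphenyl)benzofuran | C=CCc1c(OCOC)c(OC)cc2c(COC)c(-c3cc(OC)c(OC)c(OC)c3)oc12 | intermediate
12 | 7-allyl-5-methoxy-6-(methoxymethoxy)-3-methyl-2-(3,4,5-trimethoxyphenyl)benzofuran | C=CCc1c(OCOC)c(OC)cc2c(C)c(-c3cc(OC)c(OC)c(OC)c3)oc12 | intermediate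
13 | 7-allyl-5-methoxy-3-methyl-2-(3,4,5-trimethoxyphenyl)benzofuran-6-ol | C=CCc1c(O)c(OC)cc2c(C)c(-c3cc(OC)c(OC)c(OC)c3)oc12 | target

**Count**

Total steps: 8. Longest linear sequence: 8 steps (1 → 13); 5 and 9 enter in steps 3 and 6.

**Steps most likely to fail, with fallbacks**

Step 7. The methoxymethyl group may leave the oxonium intermediate without reaching C3, so that protonation of the vinyl–platinum bond gives a C3–H benzofuran, or the freed cation may alkylate an electron-rich ring. The fallback sets out from 10 and forms the same O1–C2 bond with an electrophile instead of the metal. Iodine with NaHCO3 in CH2Cl2 at rt should activate the alkyne for 5-endo-dig attack by the acetal oxygen with expulsion of the methoxymethyl group, giving 7-allyl-3-iodo-5-methoxy-6-(methoxymethoxy)-2-(3,4,5-trimethoxyphenyl)benzofuran F1; any iodine taken up reversibly by the allyl group is returned on thiosulfate work-up. Suzuki–Miyaura methylation of F1 with trimethylboroxine (Pd(PPh3)4, K2CO3, 1,4-dioxane, 90 °C) then places the methyl group on C3 directly. The fallback comes back to the route at 12, from which the acid of step 8 removes the remaining acetal to give 13.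

Step 8. The strongly stabilised C3 cation may be captured by another electron-rich ring instead of hydride, the furan C2=C3 bond may be protonated and over-reduced, or the liberated phenol may add across the neighbouring allyl group under acid. The fallback sets out from 11 and separates ionisation from reduction. Thiophenol and CF3CO2H in CH2Cl2 at 0 °C should trap the cation with a soft nucleophile and cleave the acetal with no hydride present, giving 7-allyl-5-methoxy-3-[(phenylthio)methyl]-2-(3,4,5-trimethoxyphenyl)benzofuran-6-ol F2. Radical desulfurization of F2 with Bu3SnH and azobisisobutyronitrile in toluene at 90 °C, under neutral conditions, should then give 13, where the fallback rejoins the route.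

Step 4. At 190 °C the allyl group may shift onto the bromine-bearing carbon with subsequent loss of bromine, or the acetal may not survive the heating. The fallback sets out from 1 and runs the sigmatropic shift at the aldehyde stage, where the only free ortho carbon lies between the allyloxy and formyl groups:
- Allyl bromide 5 with K2CO3 in DMF should give 5-(allyloxy)-2-bromo-4-methoxybenzaldehyde F3.
- Claisen rearrangement in PhNEt2 at 190 °C should give 2-allyl-6-bromo-3-hydroxy-4-methoxybenzaldehyde F4.
- MOMCl and i-Pr2NEt should give 2-allyl-6-bromo-4-methoxy-3-(methoxymethoxy)benzaldehyde F5.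
- Baeyer–Villiger oxidation with mCPBA and NaHCO3 in CH2Cl2 at 0 °C, where the electron-rich aldehyde should react faster than the monosubstituted alkene, should give 2-allyl-6-bromo-4-methoxy-3-(methoxymethoxy)phenyl formate F6, which is methanolysed with catalytic K2CO3.

The fallback comes back to the route at 7.

**Further compounds**

F1 | step 7 | 7-allyl-3-iodo-5-methoxy-6-(methoxymethoxy)-2-(3,4,5-trimethoxyphenyl)benzofuran | C=CCc1c(OCOC)c(OC)cc2c(I)c(-c3cc(OC)c(OC)c(OC)c3)oc12
F2 | step 8 | 7-allyl-5-methoxy-3-[(phenylthio)methyl]-2-(3,4,5-trimethoxyphenyl)benzofuran-6-ol | C=CCc1c(O)c(OC)cc2c(CSc3ccccc3)c(-c3cc(OC)c(OC)c(OC)c3)oc12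
F3 | step 4 | 5-(allyloxy)-2-bromo-4-methoxybenzaldehyde | C=CCOc1cc(C=O)c(Br)cc1OC
F4 | step 4 | 2-allyl-6-bromo-3-hydroxy-4-methoxybenzaldehyde | C=CCc1c(O)c(OC)cc(Br)c1C=O
F5 | step 4 | 2-allyl-6-bromo-4-methoxy-3-(methoxymethoxy)benzaldehyde | C=CCc1c(OCOC)c(OC)cc(Br)c1C=O
F6 | step 4 | 2-allyl-6-bromo-4-methoxy-3-(methoxymethoxy)phenyl formate | C=CCc1c(OCOC)c(OC)cc(Br)c1OC=O
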